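**Strategy**

The route rests on cutting C2–C3 in the dihydrofuran fused to ring A (the styryl-bearing ring) and C2'–C3' in the one fused to ring B (the central ring). In each ring an O-benzylic carbon (C2, C2') sits next to a diarylmethine carbon (C3, C3') that is ortho to the ether oxygen (O1, O1') on the same arene, so a diaryl carbene at C3 or C3' can insert into the neighbouring ArCH2–O C–H bond. One operation on a bis(diaryldiazomethane) therefore closes both rings, forms both C–C bonds and sets C3 and C3' under catalyst control. The precursor is a linear bis(benzyl aryl ether) bearing two 2,6-dioxygenated benzophenone hydrazones, with every phenol masked as its methyl ether.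

Key step: step 12

**Remarks on the chemistry**

- Ring B needs its carbonyl carbon between the two ring oxygens and a one-carbon handle ortho to the phenol. A ketone made from 2,4-dimethoxybenzaldehyde would carry the carbonyl para to a methoxy group and lack that carbon. Ring B is therefore built from 1,3-dimethoxybenzene, which is lithiated between its two methoxy groups, and the missing carbon is added later by ortho-formylation.
- The enantiomer of Rh2(PTAD)4 used is the one that gives the S configuration at C3 and C3'. The sense of induction is checked on a single-site model.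
- The C=N geometry of the hydrazones is left undefined, since both isomers give the same diazo compound.
- The stilbene is installed by Suzuki–Miyaura coupling, so that the E geometry and the regiochemistry come from the boronic acid.

**Route**

Step 1
Reactants: 1 1-bromo-3,5-dimethoxybenzene; 2 4-bromo-2,6-dimethoxybenzaldehyde
Product: 4 (4-bromo-2,6-dimethoxyphenyl)(3,5-dimethoxyphenyl)methanol (racemic), via (3,5-dimethoxyphenyl)magnesium bromide 3 (not isolated)
Conditions: Mg, I2 (cat.), THF, reflux; then 2, THF, 0 °C → rt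
Reagents that add atoms: none
Why: Aryl Grignard addition to an aldehyde, in which the arylmagnesium bromide does not exchange with the aryl bromide of 2 at 0 °C; the carbinol centre forms as a racemate and is removed by the oxidation in step 2.

Step 2
Reactants: 4 (4-bromo-2,6-dimethoxyphenyl)(3,5-dimethoxyphenyl)methanol
Product: 5 (4-bromo-2,6-dimethoxyphenyl)(3,5-dimethoxyphenyl)methanone
Conditions: Dess–Martin periodinane, CH2Cl2, rt
Reagents that add atoms: none
Why: Dess–Martin oxidation of a secondary diarylmethanol to the diaryl ketone under near-neutral conditions that leave the electron-rich rings and the aryl bromide untouched.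

Step 3
Reactants: 5 (4-bromo-2,6-dimethoxyphenyl)(3,5-dimethoxyphenyl)methanone
Product: 6 (4-bromo-2-hydroxy-6-methoxyphenyl)(3,5-dimethoxyphenyl)methanone
Conditions: BCl3 (1.2 equiv), CH2Cl2, −78 → 0 °C
Reagents that add atoms: none
Why: Chelation-controlled Lewis acid ether cleavage, in which boron bridges the carbonyl oxygen and one of the two equivalent ortho methoxy groups and chloride removes only that methyl group, while the second ortho ether (deactivated once the boron chelate exists) and the non-chelating 3,5-dimethoxy groups remain.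

Step 4
Reactants: 7 1,3-dimethoxybenzene; 8 3,5-dimethoxybenzaldehyde
Product: 10 (2,6-dimethoxyphenyl)(3,5-dimethoxyphenyl)methanol (racemic), via (2,6-dimethoxyphenyl)lithium 9 (not isolated)
Conditions: n-BuLi, THF, 0 °C → rt; then 8, THF, −78 °C → rt
Reagents that add atoms: none
Why: Directed ortho-metalation, in which n-BuLi removes the proton between the two methoxy groups of 7 (the most acidic site, held by both oxygens), followed by addition of the aryllithium to the aldehyde; the carbinol centre forms as a racemate and is removed by the oxidation in step 5.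

Step 5
Reactants: 10 (2,6-dimethoxyphenyl)(3,5-dimethoxyphenyl)methanol
Product: 11 (2,6-dimethoxyphenyl)(3,5-dimethoxyphenyl)methanone
Conditions: Dess–Martin periodinane, CH2Cl2, rt
Reagents that add atoms: none
Why: Dess–Martin oxidation of a diarylmethanol to the benzophenone, as in step 2.

Step 6
Reactants: 11 (2,6-dimethoxyphenyl)(3,5-dimethoxyphenyl)methanone
Product: 12 (2-hydroxy-6-methoxyphenyl)(3,5-dimethoxyphenyl)methanone
Conditions: BCl3 (1.2 equiv), CH2Cl2, −78 → 0 °C
Reagents that add atoms: none
Why: Chelation-controlled mono-demethylation ortho to the carbonyl group as in step 3; the two ortho methoxy groups are equivalent, so no regiochemical question arises.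

Step 7
Reactants: 12 (2-hydroxy-6-methoxyphenyl)(3,5-dimethoxyphenyl)methanone
Product: 13 3-(3,5-dimethoxybenzoyl)-2-hydroxy-4-methoxybenzaldehyde
Conditions: MgCl2 (anhydrous), Et3N, (CH2O)n, MeCN, reflux
Reagents that add atoms: paraformaldehyde (reacts as formaldehyde), C=O
Why: Magnesium-mediated ortho-formylation of a phenol (Casnati–Skattebøl reaction), in which the magnesium phenoxide delivers formaldehyde to the only free ortho position, which is also para to the methoxy group, and the resulting benzylic alkoxide is oxidised to the aldehyde by hydride transfer to a second formaldehyde.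

Step 8
Reactants: 13 3-(3,5-dimethoxybenzoyl)-2-hydroxy-4-methoxybenzaldehyde; 14 2,4-dimethoxybenzyl alcohol
Product: 15 3-(3,5-dimethoxybenzoyl)-2-[(2,4-dimethoxyphenyl)methoxy]-4-methoxybenzaldehyde
Conditions: PPh3, DIAD, THF, 0 °C → rt
Reagents that add atoms: none
Why: Mitsunobu etherification, in which the acidic, doubly ortho-acylated phenol protonates the betaine quickly and its phenoxide is alkylated at oxygen by the benzylic oxyphosphonium ion, so the unstable 2,4-dimethoxybenzyl halide is not needed.

Step 9
Reactants: 15 3-(3,5-dimethoxybenzoyl)-2-[(2,4-dimethoxyphenyl)methoxy]-4-methoxybenzaldehyde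
Product: 16 {2-[(2,4-dimethoxyphenyl)methoxy]-3-(hydroxymethyl)-6-methoxyphenyl}(3,5-dimethoxyphenyl)methanone
Conditions: NaBH4 (0.5 equiv), THF/MeOH, −10 → 0 °C
Reagents that add atoms: none
Why: Chemoselective borohydride reduction of the aldehyde, since the diaryl ketone is flanked by two ortho alkoxy groups, twisted out of conjugation and shielded, and reacts far more slowly.

Step 10
Reactants: 16 {2-[(2,4-dimethoxyphenyl)methoxy]-3-(hydroxymethyl)-6-methoxyphenyl}(3,5-dimethoxyphenyl)methanone; 6 (4-bromo-2-hydroxy-6-methoxyphenyl)(3,5-dimethoxyphenyl)methanone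
Product: 17 {4-bromo-2-[(3-(3,5-dimethoxybenzoyl)-2-[(2,4-dimethoxyphenyl)methoxy]-4-methoxyphenyl)methoxy]-6-methoxyphenyl}(3,5-dimethoxyphenyl)methanone (diketone diether)
Conditions: PPh3, DIAD, THF, 0 °C → rt
Reagents that add atoms: none
Why: Mitsunobu etherification of the ortho-acyl phenol 6 with the primary, electron-rich benzylic alcohol 16, which joins the two halves under neutral conditions that both ketones and the acid-labile benzyl ether tolerate.

Step 11
Reactants: 17 diketone diether
Product: 18 bis-hydrazone of 17 (both C=O replaced by C=N–NH2)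
Conditions: N2H4·H2O (large excess), AcOH (cat.), n-BuOH, 110 °C, sealed tube
Reagents that add atoms: hydrazine (as the monohydrate), NN
Why: Hydrazone condensation, driven at the two hindered carbonyl groups by a large excess of hydrazine and heat; the aryl bromide and the aryl and benzyl ethers are inert to hydrazine, and the excess suppresses azine formation.

Step 12
Reactants: 18 bis-hydrazone
Product: 20 (2R,3S)-6-bromo-3-(3,5-dimethoxyphenyl)-2-[(2R,3S)-2-(2,4-dimethoxyphenyl)-3-(3,5-dimethoxyphenyl)-4-methoxy-2,3-dihydro-1-benzofuran-7-yl]-4-methoxy-2,3-dihydro-1-benzofuran (cis,cis), via bis(diazo) diether 19 (not isolated)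
Conditions: MnO2 (activated, 10 equiv per hydrazone), CH2Cl2, 0 °C → rt, dark; filtration through Celite under argon; filtrate added slowly to Rh2(PTAD)4 (2 mol%; ligand antipode chosen for 20), CH2Cl2, −20 °C → rt
Reagents that add atoms: none
Why: MnO2 dehydrogenates both hydrazones to the bis(diaryldiazomethane) 19, and on Rh2(PTAD)4 (divalent rhodium) each diazo carbon loses N2 to give a donor/donor rhodium carbene that inserts in a concerted, asynchronous, hydride-shift-like way into the ArCH2–O C–H bond lying 1,5 to it. The closest known reaction is the enantioselective intramolecular C–H insertion of 2-(benzyloxy)aryl aryl diazomethanes to cis-2,3-diaryl-2,3-dihydrobenzofurans with chiral dirhodium tetracarboxylates, run here at two sites of one molecule. The ring on ring A closes by C3–C2 bond formation between the ring A carbene carbon and the methylene of the ring A–O–CH2–ring B ether, and the ring on ring B closes by C3'–C2' bond formation with the methylene of the 2,4-dimethoxybenzyl ether, each as a five-membered closure in which O1 or O1' is already in place. C3 and C3' (both S) are set by the chiral carboxylate pocket of the catalyst, which fixes the face of each carbene that accepts the hydrogen, while C2 and C2' (both R) follow from the compact transition state that places the two aryl groups cis and are therefore set relative to C3 and C3'. The step needs site selectivity for the benzylic methylene over the flanking methoxy C–H bonds, which the substrate secures because only the methylene C–H is activated by both an oxygen and an electron-rich aryl group; the two sites cannot cross over, since the ring B carbene sits meta to the ring A-linked methylene. Because both events are catalyst-controlled, the minor sense of either insertion should end in a separable diastereomer, and slow addition of 19 to the catalyst should keep azine and alkene formation low.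

Step 13
Reactants: 20 cis,cis-bis(dihydrobenzofuran) bromide
Product: 21 (2S,3S)-6-bromo-3-(3,5-dimethoxyphenyl)-2-[(2S,3S)-2-(2,4-dimethoxyphenyl)-3-(3,5-dimethoxyphenyl)-4-methoxy-2,3-dihydro-1-benzofuran-7-yl]-4-methoxy-2,3-dihydro-1-benzofuran (trans,trans)
Conditions: CF3CO2H (10 vol%), CH2Cl2 (0.01 M), 0 °C → rt
Reagents that add atoms: none
Why: Acid-catalysed epimerisation by SN1-type ring opening and reclosure, in which protonation of O1 or O1' gives a benzylic cation at C2 or C2' stabilised by its 2,4-dioxygenated aryl group and the phenol recloses under thermodynamic control to the trans ring (C2 and C2' become S), while C3 and C3' have no pathway to invert; high dilution disfavours intermolecular Friedel–Crafts capture.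

Step 14
Reactants: 21 trans,trans-bis(dihydrobenzofuran) bromide; 22 (E)-2-(4-methoxyphenyl)vinylboronic acid
Product: 23 nona-O-methyl gnetumontanin B
Conditions: Pd(PPh3)4 (5 mol%), K2CO3, 1,4-dioxane/H2O, 85 °C
Reagents that add atoms: none
Why: Suzuki–Miyaura coupling of an unhindered aryl bromide with an alkenylboronic acid on zerovalent palladium, which proceeds with retention of the E geometry and under a mild base that does not touch the dihydrofuran stereocentres.

Step 15
Reactants: 23 nona-O-methyl gnetumontanin B
Product: 24 gnetumontanin B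
Conditions: BBr3 (1 M in CH2Cl2, about 18 equiv), CH2Cl2, −78 → 0 °C
Reagents that add atoms: none
Why: Lewis acid cleavage of aryl methyl ethers (bromide attacks the O-methyl carbon of each ether–boron complex), a known way to unmask methylated stilbene oligomers; should a C2–O bond ionise transiently, it is expected to reclose to the thermodynamically preferred trans ring already present.

**Compound list**

1 | 1-bromo-3,5-dimethoxybenzene | COc1cc(Br)cc(OC)c1 | starting material
2 | 4-bromo-2,6-dimethoxybenzaldehyde | COc1cc(Br)cc(OC)c1C=O | starting material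
3 | (3,5-dimethoxyphenyl)magnesium bromide | COc1cc(OC)cc([Mg]Br)c1 | intermediate (not isolated)
4 | (4-bromo-2,6-dimethoxyphenyl)(3,5-dimethoxyphenyl)methanol, racemic | COc1cc(OC)cc(C(O)c2c(OC)cc(Br)cc2OC)c1 | intermediate
5 | (4-bromo-2,6-dimethoxyphenyl)(3,5-dimethoxyphenyl)methanone | COc1cc(OC)cc(C(=O)c2c(OC)cc(Br)cc2OC)c1 | intermediate
6 | (4-bromo-2-hydroxy-6-methoxyphenyl)(3,5-dimethoxyphenyl)methanone | COc1cc(OC)cc(C(=O)c2c(O)cc(Br)cc2OC)c1 | intermediate
7 | 1,3-dimethoxybenzene | COc1cccc(OC)c1 | starting material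
8 | 3,5-dimethoxybenzaldehyde | COc1cc(OC)cc(C=O)c1 | starting material
9 | (2,6-dimethoxyphenyl)lithium | COc1cccc(OC)c1[Li] | intermediate (not isolated)
10 | (2,6-dimethoxyphenyl)(3,5-dimethoxyphenyl)methanol, racemic | COc1cc(OC)cc(C(O)c2c(OC)cccc2OC)c1 | intermediate
11 | (2,6-dimethoxyphenyl)(3,5-dimethoxyphenyl)methanone | COc1cc(OC)cc(C(=O)c2c(OC)cccc2OC)c1 | intermediate
12 | (2-hydroxy-6-methoxyphenyl)(3,5-dimethoxyphenyl)methanone | COc1cc(OC)cc(C(=O)c2c(O)cccc2OC)c1 | intermediate
13 | 3-(3,5-dimethoxybenzoyl)-2-hydroxy-4-methoxybenzaldehyde | O=Cc1ccc(OC)c(C(=O)c2cc(OC)cc(OC)c2)c1O | intermediate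
14 | 2,4-dimethoxybenzyl alcohol | COc1ccc(CO)c(OC)c1 | starting material
15 | 3-(3,5-dimethoxybenzoyl)-2-[(2,4-dimethoxyphenyl)methoxy]-4-methoxybenzaldehyde | O=Cc1ccc(OC)c(C(=O)c2cc(OC)cc(OC)c2)c1OCc1ccc(OC)cc1OC | intermediate
16 | {2-[(2,4-dimethoxyphenyl)methoxy]-3-(hydroxymethyl)-6-methoxyphenyl}(3,5-dimethoxyphenyl)methanone | OCc1ccc(OC)c(C(=O)c2cc(OC)cc(OC)c2)c1OCc1ccc(OC)cc1OC | intermediate
17 | diketone diether: {4-bromo-2-[(3-(3,5-dimethoxybenzoyl)-2-[(2,4-dimethoxyphenyl)methoxy]-4-methoxyphenyl)methoxy]-6-methoxyphenyl}(3,5-dimethoxyphenyl)methanone | Brc1cc(OC)c(C(=O)c2cc(OC)cc(OC)c2)c(OCc2ccc(OC)c(C(=O)c3cc(OC)cc(OC)c3)c2OCc2ccc(OC)cc2OC)c1 | intermediate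
18 | bis-hydrazone of 17 (C=N geometry undefined) | Brc1cc(OC)c(C(=NN)c2cc(OC)cc(OC)c2)c(OCc2ccc(OC)c(C(=NN)c3cc(OC)cc(OC)c3)c2OCc2ccc(OC)cc2OC)c1 | intermediate
19 | bis(diazo) diether (precursor of the key step) | Brc1cc(OC)c(C(=[N+]=[N-])c2cc(OC)cc(OC)c2)c(OCc2ccc(OC)c(C(=[N+]=[N-])c3cc(OC)cc(OC)c3)c2OCc2ccc(OC)cc2OC)c1 | intermediate (not isolated)
20 | cis,cis-bis(dihydrobenzofuran) bromide, (2R,3S,2'R,3'S), octamethyl ether | Brc1cc(OC)c2c(c1)O[C@@H](c1ccc(OC)c3c1O[C@@H](c1ccc(OC)cc1OC)[C@H]3c1cc(OC)cc(OC)c1)[C@H]2c1cc(OC)cc(OC)c1 | intermediate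
21 | trans,trans-bis(dihydrobenzofuran) bromide, (2S,3S,2'S,3'S), octamethyl ether | Brc1cc(OC)c2c(c1)O[C@H](c1ccc(OC)c3c1O[C@H](c1ccc(OC)cc1OC)[C@H]3c1cc(OC)cc(OC)c1)[C@H]2c1cc(OC)cc(OC)c1 | intermediate
22 | (E)-2-(4-methoxyphenyl)vinylboronic acid | COc1ccc(/C=C/B(O)O)cc1 | starting material
23 | nona-O-methyl gnetumontanin B, (2S,3S,2'S,3'S), E-alkene | COc1ccc(/C=C/c2cc(OC)c3c(c2)O[C@H](c2ccc(OC)c4c2O[C@H](c2ccc(OC)cc2OC)[C@H]4c2cc(OC)cc(OC)c2)[C@H]3c2cc(OC)cc(OC)c2)cc1 | intermediate
24 | gnetumontanin B, (2S,3S,2'S,3'S), E-alkene | Oc1ccc(/C=C/c2cc(O)c3c(c2)O[C@H](c2ccc(O)c4c2O[C@H](c2ccc(O)cc2O)[C@H]4c2cc(O)cc(O)c2)[C@H]3c2cc(O)cc(O)c2)cc1 | target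

**Step count and risk**

Total step count: 15. Longest linear sequence: 12 steps (7 → 24, steps 4 to 15).

Steps most likely to fail:

1. Step 12 (double carbene C–H insertion). With two diazo groups in one molecule, coupling between a carbene and the remaining diazo group (azine or alkene formation), or a slow second insertion at the more crowded ring B site, could erode the yield and the diastereomeric purity. The fallback closes the rings one at a time and sets out from 16. Silylation (TBSCl, imidazole, DMF) gives the silyl ether F1. Hydrazine hydrate under the conditions of step 11 gives the mono-hydrazone F2. MnO2 converts this into the diazo compound F3 (not isolated), and the appropriate enantiomer of Rh2(PTAD)4 closes the ring on ring B to give the cis-dihydrobenzofuran silyl ether F4. TBAF in THF frees the benzylic alcohol F5, and Mitsunobu etherification with 6 gives the ring A ketone F6. Hydrazine hydrate gives the hydrazone F7, MnO2 gives the diazo compound F8 (not isolated), and the second insertion on Rh2(PTAD)4 of the appropriate handedness comes back to the route at 20.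

2. Step 11 (bis-hydrazone formation). Condensation at two carbonyl groups that are each flanked by two ortho oxygens may stall at the mono-hydrazone, and prolonged heating may start to cleave the benzylic ethers. The fallback sets out from 17 and replaces the equilibrium condensation by a silyl-transfer condensation. 1,2-Bis(tert-butyldimethylsilyl)hydrazine with Sc(OTf)3 (catalytic) in ClCH2CH2Cl at rt to 60 °C gives the bis(N-silylhydrazone) F9, the carbonyl oxygens leaving as the silanol. TBAF in THF at 0 °C then removes the N-silyl groups and comes back to the route at 18.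

3. Step 15 (ninefold demethylation). During the long exposure to BBr3 needed for nine ethers, the electron-rich stilbene or the C2–O and C2'–O bonds may ionise, which would lead to oligomerisation or incomplete cleavage. The fallback moves the demethylation ahead of the stilbene and sets out from 21. BBr3 in CH2Cl2 removes the eight methyl ethers and gives the octaphenol bromide F10. Ac2O and pyridine give the octaacetate F11. A Heck reaction with 4-acetoxystyrene (Pd(OAc)2, P(o-tol)3, Et3N, DMF, 90 °C) gives the nonaacetate F12. Catalytic K2CO3 in methanol at 0 °C removes the acetates by transesterification and comes back to the route at 24.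

**Further compounds**

F1 | step 12 | {3-[(tert-butyldimethylsilyloxy)methyl]-2-[(2,4-dimethoxyphenyl)methoxy]-6-methoxyphenyl}(3,5-dimethoxyphenyl)methanone | CC(C)(C)[Si](C)(C)OCc1ccc(OC)c(C(=O)c2cc(OC)cc(OC)c2)c1OCc1ccc(OC)cc1OC
F2 | step 12 | hydrazone of F1 (C=N geometry undefined) | CC(C)(C)[Si](C)(C)OCc1ccc(OC)c(C(=NN)c2cc(OC)cc(OC)c2)c1OCc1ccc(OC)cc1OC
F3 | step 12 | diazo compound from F2 | CC(C)(C)[Si](C)(C)OCc1ccc(OC)c(C(=[N+]=[N-])c2cc(OC)cc(OC)c2)c1OCc1ccc(OC)cc1OC
F4 | step 12 | tert-butyl{[(2R,3S)-2-(2,4-dimethoxyphenyl)-3-(3,5-dimethoxyphenyl)-4-methoxy-2,3-dihydro-1-benzofuran-7-yl]methoxy}dimethylsilane (cis) | CC(C)(C)[Si](C)(C)OCc1ccc(OC)c2c1O[C@@H](c1ccc(OC)cc1OC)[C@H]2c1cc(OC)cc(OC)c1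
F5 | step 12 | [(2R,3S)-2-(2,4-dimethoxyphenyl)-3-(3,5-dimethoxyphenyl)-4-methoxy-2,3-dihydro-1-benzofuran-7-yl]methanol (cis) | OCc1ccc(OC)c2c1O[C@@H](c1ccc(OC)cc1OC)[C@H]2c1cc(OC)cc(OC)c1
F6 | step 12 | (4-bromo-2-{[(2R,3S)-2-(2,4-dimethoxyphenyl)-3-(3,5-dimethoxyphenyl)-4-methoxy-2,3-dihydro-1-benzofuran-7-yl]methoxy}-6-methoxyphenyl)(3,5-dimethoxyphenyl)methanone | Brc1cc(OC)c(C(=O)c2cc(OC)cc(OC)c2)c(OCc2ccc(OC)c3c2O[C@@H](c2ccc(OC)cc2OC)[C@H]3c2cc(OC)cc(OC)c2)c1
F7 | step 12 | hydrazone of F6 (C=N geometry undefined) | Brc1cc(OC)c(C(=NN)c2cc(OC)cc(OC)c2)c(OCc2ccc(OC)c3c2O[C@@H](c2ccc(OC)cc2OC)[C@H]3c2cc(OC)cc(OC)c2)c1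
F8 | step 12 | diazo compound from F7 | Brc1cc(OC)c(C(=[N+]=[N-])c2cc(OC)cc(OC)c2)c(OCc2ccc(OC)c3c2O[C@@H](c2ccc(OC)cc2OC)[C@H]3c2cc(OC)cc(OC)c2)c1
F9 | step 11 | bis(N-tert-butyldimethylsilylhydrazone) of 17 (C=N geometry undefined) | Brc1cc(OC)c(C(=NN[Si](C)(C)C(C)(C)C)c2cc(OC)cc(OC)c2)c(OCc2ccc(OC)c(C(=NN[Si](C)(C)C(C)(C)C)c3cc(OC)cc(OC)c3)c2OCc2ccc(OC)cc2OC)c1
F10 | step 15 | octaphenol bromide, (2S,3S,2'S,3'S) | Brc1cc(O)c2c(c1)O[C@H](c1ccc(O)c3c1O[C@H](c1ccc(O)cc1O)[C@H]3c1cc(O)cc(O)c1)[C@H]2c1cc(O)cc(O)c1
F11 | step 15 | octaacetate of the octaphenol bromide, (2S,3S,2'S,3'S) | Brc1cc(OC(C)=O)c2c(c1)O[C@H](c1ccc(OC(C)=O)c3c1O[C@H](c1ccc(OC(C)=O)cc1OC(C)=O)[C@H]3c1cc(OC(C)=O)cc(OC(C)=O)c1)[C@H]2c1cc(OC(C)=O)cc(OC(C)=O)c1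
F12 | step 15 | nonaacetate of gnetumontanin B, (2S,3S,2'S,3'S), E-alkene | CC(=O)Oc1ccc(/C=C/c2cc(OC(C)=O)c3c(c2)O[C@H](c2ccc(OC(C)=O)c4c2O[C@H](c2ccc(OC(C)=O)cc2OC(C)=O)[C@H]4c2cc(OC(C)=O)cc(OC(C)=O)c2)[C@H]3c2cc(OC(C)=O)cc(OC(C)=O)c2)cc1
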